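A direct plan would build the bicyclo[3.2.1]octane acid A1 (rings C and D, 15-acetate in place, C16=C17 masked as a phenylthiomethyl group) from nopinone, make the ring A dienone chloride A2 by a Diels–Alder reaction, join them as ester A3, close the lactone last by adding a C9 radical to C10 (giving A4), and then unmask the exo-methylene.
Its weakest steps would be:
- The late radical lactone closure: a 6-exo addition through an ester tether would have to form the C9–C10 bond between a tertiary and a quaternary carbon and set C9, C10 and C5 at once, on the most advanced intermediate and without close precedent.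
- The C15 carbinol: the aldol closure of ring D should give the wrong (exo) alcohol, which would have to be equilibrated and trapped by a Tishchenko-type redox step.
- The thioether mask of C16=C17: it would be carried from ring D formation to the last step, would create an uncontrolled C16 centre, and its sulfoxide pyrolysis would put the C6 aldehyde and the enone at risk.

**Retrosynthetic overview of the new route** (ent-kaurane numbering: C7 lactone carbonyl, C20 lactone CH2, C6 aldehyde, C17 exo-methylene)
- Feature used: C8 lies between the lactone carbonyl C7 and the oxygenated C15, so it is the α-carbon of a 2-oxocyclopentanecarboxylate. Ring D is bought as that β-keto ester, and the bridge C9–C11–C12 of the bicyclo[3.2.1]octane is annulated across its C8 and C13 from an allyl unit on C10 of ring A.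
- Key disconnection C8–C9: a palladium-catalysed intramolecular allylic alkylation of the C20 β-keto ester closes lactone ring B and sets quaternary C8 and C9 together. Second disconnection C12–C13: a 6-exo radical conjugate addition closes ring C.
- Ring order: A (4,4-dimethylcyclohexadienone, C5 set by catalysis), then B, then C; ring D is never closed. C10 is relayed from C5 by two aldol additions, C8 and C9 from C10, C13 is forced, and C15 comes from exo-face hydride on the ketone that activated C8.
- Avoided by design: no radical lactone closure onto quaternary C10, no correction of the C15 carbinol, and no mask carried through the route (C17 enters in the ring C step and is unveiled two steps later).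

Key step: step 6

Remark: 4,4-dimethylcyclohexa-2,5-dien-1-one (1) is taken as a catalogue compound; otherwise it is one step (IBX or DDQ) from 4,4-dimethylcyclohex-2-en-1-one.

Step 1
Reactants: 1 4,4-dimethylcyclohexa-2,5-dien-1-one
Product: 2 (5R)-5-ethenyl-4,4-dimethylcyclohex-2-en-1-one
Conditions: K[CH2=CHBF3] (1.1 equiv), [Rh(cod)2]PF6 (3 mol %), (R)-BINAP (3.3 mol %), toluene/H2O, 100 °C
Reagents that add atoms: potassium vinyltrifluoroborate, C=C[B-](F)(F)F.[K+]
Why: The rhodium-catalysed asymmetric conjugate addition (Hayashi–Miyaura reaction) to one of the two homotopic enone units desymmetrises the dienone and sets C5; (S)-BINAP is known to give (S)-3-substituted cyclohexanones, so (R)-BINAP should give the (5R) enone, and one equivalent of borate limits a second addition.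

Step 2
Reactants: 2 (5R)-5-ethenyl-4,4-dimethylcyclohex-2-en-1-one
Product: 4 (5S)-5-(dimethoxymethyl)-4,4-dimethylcyclohex-2-en-1-one, via keto aldehyde 3 (not isolated)
Conditions: O3, CH2Cl2/MeOH, −78 °C; Me2S; then HC(OMe)3, CeCl3·7H2O (10 mol %), MeOH, rt
Reagents that add atoms: trimethyl orthoformate, COC(OC)OC
Why: Ozonolysis should cleave the electron-rich vinyl group much faster than the enone alkene, and the cerium-promoted acetalisation masks only the aldehyde (not the conjugated ketone), so the future C6 is protected before the epimerisable centre C5 sees any base.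

Step 3
Reactants: 4 (5S)-5-(dimethoxymethyl)-4,4-dimethylcyclohex-2-en-1-one
Product: 5 (5S)-5-(dimethoxymethyl)-6-(hydroxymethyl)-4,4-dimethylcyclohex-2-en-1-one (both C6 epimers)
Conditions: LiN(i-Pr)2 (1.1 equiv), THF, −78 °C; CH2O (gas, from paraformaldehyde), −78 °C; AcOH
Reagents that add atoms: formaldehyde, C=O
Why: Kinetic deprotonation can occur only at C10 (C2 is vinylic, C4 quaternary), and the lithium enolate adds to monomeric formaldehyde in an aldol addition that installs C20; the configuration at C10 does not matter because this centre is enolised again in step 4.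

Step 4
Reactants: 5 (5S)-5-(dimethoxymethyl)-6-(hydroxymethyl)-4,4-dimethylcyclohex-2-en-1-one
Product: 6 (5R,6S)-5-(dimethoxymethyl)-6-(hydroxymethyl)-6-(1-hydroxyprop-2-en-1-yl)-4,4-dimethylcyclohex-2-en-1-one (both carbinol epimers)
Conditions: LiN(i-Pr)2 (2.3 equiv), THF, −78 to −40 °C; acrolein (1.3 equiv), −78 °C; AcOH, −78 °C
Reagents that add atoms: acrolein, C=CC=O
Why: The alkoxide enolate (dianion) adds 1,2 to acrolein in an aldol addition from the face opposite the pseudo-axial dimethoxymethyl group on C5, which puts the new C9 arm trans and the hydroxymethyl group (C20) cis to C6 and so sets quaternary C10; the carbinol centre C9 forms as a mixture and is erased in step 6.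

Step 5
Reactants: 6 (5R,6S)-5-(dimethoxymethyl)-6-(hydroxymethyl)-6-(1-hydroxyprop-2-en-1-yl)-4,4-dimethylcyclohex-2-en-1-one; 7 tert-butyl 2-oxocyclopentane-1-carboxylate
Product: 8 [(1S,6R)-6-(dimethoxymethyl)-1-(1-hydroxyprop-2-en-1-yl)-5,5-dimethyl-2-oxocyclohex-3-en-1-yl]methyl 2-oxocyclopentane-1-carboxylate
Conditions: 7 (1.1 equiv), toluene, 110 °C, N2 sweep
Reagents that add atoms: none
Why: Thermal transacylation of a tert-butyl β-keto ester through its α-oxoketene (loss of tert-butanol) should acylate the primary C20 alcohol under neutral conditions, which avoids retro-aldol cleavage of the β-hydroxy ketone and spares the more hindered secondary allylic alcohol.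

Step 6
Reactants: 8 [(1S,6R)-6-(dimethoxymethyl)-1-(1-hydroxyprop-2-en-1-yl)-5,5-dimethyl-2-oxocyclohex-3-en-1-yl]methyl 2-oxocyclopentane-1-carboxylate
Product: 9 dispiro keto lactone (5R,8S,9S,10S): δ-lactone ring B spiro at C8 to a 2-oxocyclopentane (ring D) and at C10 to ring A, with an ethenyl group (C11=C12) on C9
Conditions: Pd(PPh3)4 (5 mol %), Et3B (0.6 equiv), THF (degassed), 25 to 50 °C
Reagents that add atoms: none
Why: This is a Tsuji–Trost allylic alkylation with direct, borane-promoted use of the allylic alcohol: Et3B turns the C9 hydroxyl into a leaving group, zerovalent palladium ionises it to the syn π-allyl complex C9–C11–C12 (which erases the carbinol centre), and the β-keto ester enolate attacks C9 anti to palladium. The closest known reaction type is the palladium-catalysed cyclisation of allylic β-keto esters to α-acyl β-vinyl lactones. Ring B closes 6-exo at the inner allyl terminus, because attack at C12 would give an eight-membered lactone that needs either a trans double bond in the ring or the anti π-allyl isomer, which the quaternary C10 disfavours. C9 is controlled by C10: in the reacting conformer C11 is turned away from the bulky C5 arm, palladium lies on the side of the flat C1 carbonyl and the enolate, held by the C20 tether, comes from the other side, so that C11 should end trans to C5 on the lactone. C8 is controlled by the enolate shape: without a chelating cation the ketone oxygen points away from the lactone carbonyl, which places C15 trans and C14 cis to the vinyl group, as the later C12–C13 bridge requires. The step needs C- over O-allylation (soft enolate, six- against eight-membered ring) and tolerance of the ring A enone, which does not react with π-allyl palladium.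

Step 7
Reactants: 9 dispiro keto lactone (5R,8S,9S,10S)
Product: 10 dispiro enone lactone (5R,8S,9S,10S): as 9 with a C13=C16 double bond (2-oxocyclopent-3-ene ring D)
Conditions: IBX (2.5 equiv), 4-methoxypyridine N-oxide (2.5 equiv), DMSO, 25 to 45 °C
Reagents that add atoms: none
Why: In this IBX dehydrogenation of a ketone to its enone, C16 is the only enolisable position in the molecule (C8 and C10 are quaternary, C5 is next to an acetal), so only the ring D cyclopentenone can form.

Step 8
Reactants: 10 dispiro enone lactone (5R,8S,9S,10S)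
Product: 13 (5R,8S,9S,10S,13R)-tetracyclic 15-ketone with a (dimethylamino)methyl group on C16 and C6 as dimethyl acetal, via alkylborane 11 (not isolated), via boron enolate 12 (not isolated)
Conditions: catecholborane (1.1 equiv), RhCl(PPh3)3 (2 mol %), THF, 0 °C; then DMPU, air (syringe pump), rt; then [CH2=NMe2]I (2 equiv), rt; aq. NaHCO3
Reagents that add atoms: dimethyl(methylidene)ammonium iodide (Eschenmoser's salt), C=[N+](C)C.[I-]
Why: Rhodium-catalysed hydroboration takes the only terminal alkene anti-Markovnikov and leaves the ketones, oxygen then releases the primary C12 radical from the B-alkylcatecholborane, which closes ring C (and with it the bicyclo[3.2.1]octane) by a 6-exo-trig conjugate addition to C13 of the cyclopentenone — C13 can be reached only on the face of ring D that carries C9, so its configuration is forced — and the chain-carrying boron enolate is aminomethylated at C16 by the iminium salt (Mannich reaction), which stores the future C17.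

Step 9
Reactants: 13 (5R,8S,9S,10S,13R)-tetracyclic 15-ketone with a (dimethylamino)methyl group on C16
Product: 15 (5R,8S,9S,10S,13R,15R)-15-acetate with a (dimethylamino)methyl group on C16 and C6 as dimethyl acetal, via amino alcohol 14 (not isolated)
Conditions: NaBH4 (1.2 equiv), THF/MeOH (10:1), −40 °C; then Ac2O, Et3N, DMAP (cat.), CH2Cl2, rt
Reagents that add atoms: acetic anhydride, CC(=O)OC(C)=O
Why: NaBH4 at low temperature should reduce the strained, saturated bridged cyclopentanone faster than the hindered conjugated ring A ketone (the selectivity known from the Wieland–Miescher ketone), hydride enters from the open exo face (the side of C14) because the endo face is shielded by C9 and C11, which gives the endo (15R) alcohol, and this is acetylated directly.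

Step 10
Reactants: 15 (5R,8S,9S,10S,13R,15R)-15-acetate with a (dimethylamino)methyl group on C16
Product: 17 6-dimethyl acetal of the target (5R,8S,9S,10S,13R,15R), via amine N-oxide 16 (not isolated)
Conditions: mCPBA (1.05 equiv), K2CO3, CH2Cl2, 0 °C; then toluene, 90 °C
Reagents that add atoms: none
Why: mCPBA oxidises the tertiary amine much faster than the electron-poor enone alkene, and the amine oxide undergoes Cope elimination (syn, five-membered transition state) through its only β-hydrogen, on C16, so only the exocyclic C16=C17 alkene can form and no stereocentre is touched.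

Step 11
Reactants: 17 6-dimethyl acetal of the target
Product: 18 target CNP0108627.4
Conditions: 1 M HCl, THF, 0 °C to rt
Reagents that add atoms: water, O
Why: Mild acid hydrolysis of the dimethyl acetal should free the C6 aldehyde without touching the allylic acetate, the lactone or the enone, and C5 keeps the configuration set in step 1.

**Compound list**
1 | 4,4-dimethylcyclohexa-2,5-dien-1-one | CC1(C)C=CC(=O)C=C1 | starting material
2 | (5R)-5-ethenyl-4,4-dimethylcyclohex-2-en-1-one | O=C1C=CC(C)(C)[C@@H](C=C)C1 | intermediate
3 | (1S)-2,2-dimethyl-5-oxocyclohex-3-ene-1-carbaldehyde | O=C1C=CC(C)(C)[C@@H](C=O)C1 | intermediate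
4 | (5S)-5-(dimethoxymethyl)-4,4-dimethylcyclohex-2-en-1-one | O=C1C=CC(C)(C)[C@@H](C(OC)OC)C1 | intermediate
5 | (5S)-5-(dimethoxymethyl)-6-(hydroxymethyl)-4,4-dimethylcyclohex-2-en-1-one (C6 epimers) | O=C1C=CC(C)(C)[C@@H](C(OC)OC)C1CO | intermediate
6 | (5R,6S)-5-(dimethoxymethyl)-6-(hydroxymethyl)-6-(1-hydroxyprop-2-en-1-yl)-4,4-dimethylcyclohex-2-en-1-one (carbinol epimers) | OC[C@@]1(C(O)C=C)C(=O)C=CC(C)(C)[C@H]1C(OC)OC | intermediate
7 | tert-butyl 2-oxocyclopentane-1-carboxylate | CC(C)(C)OC(=O)C1CCCC1=O | starting material
8 | [(1S,6R)-6-(dimethoxymethyl)-1-(1-hydroxyprop-2-en-1-yl)-5,5-dimethyl-2-oxocyclohex-3-en-1-yl]methyl 2-oxocyclopentane-1-carboxylate | O=C1CCCC1C(=O)OC[C@@]1(C(O)C=C)C(=O)C=CC(C)(C)[C@H]1C(OC)OC | intermediate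
9 | dispiro keto lactone (5R,8S,9S,10S; ent-kaurane numbering): δ-lactone spiro at C8 to 2-oxocyclopentane and at C10 to the 6-(dimethoxymethyl)-5,5-dimethyl-2-oxocyclohex-3-ene ring, ethenyl on C9 | C=C[C@@H]1[C@]2(CCCC2=O)C(=O)OC[C@]13C(=O)C=CC(C)(C)[C@H]3C(OC)OC | intermediate
10 | dispiro enone lactone (5R,8S,9S,10S): as 9 with a 2-oxocyclopent-3-ene ring D (C13=C16) | C=C[C@@H]1[C@]2(CC=CC2=O)C(=O)OC[C@]13C(=O)C=CC(C)(C)[C@H]3C(OC)OC | intermediate
11 | B-alkylcatecholborane of 10 (1,3,2-benzodioxaborol-2-yl on C12) | B1(CC[C@@H]2[C@]3(CC=CC3=O)C(=O)OC[C@]24C(=O)C=CC(C)(C)[C@H]4C(OC)OC)Oc2ccccc2O1 | intermediate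
12 | catecholboron enolate (C15–O–B, C15=C16) of the tetracyclic 15-ketone | C1(OB2Oc3ccccc3O2)=C[C@@H]2CC[C@@H]3[C@]1(C2)C(=O)OC[C@]34C(=O)C=CC(C)(C)[C@H]4C(OC)OC | intermediate
13 | (5R,8S,9S,10S,13R)-16-[(dimethylamino)methyl]-15-oxo tetracycle, C6 as dimethyl acetal (C16 epimers) | CN(C)CC1[C@@H]2CC[C@@H]3[C@](C2)(C(=O)OC[C@]34C(=O)C=CC(C)(C)[C@H]4C(OC)OC)C1=O | intermediate
14 | (15R)-15-hydroxy analogue of 13 (endo alcohol) | CN(C)CC1[C@@H]2CC[C@@H]3[C@](C2)(C(=O)OC[C@]34C(=O)C=CC(C)(C)[C@H]4C(OC)OC)[C@@H]1O | intermediate
15 | (15R)-15-acetoxy-16-[(dimethylamino)methyl] tetracycle, C6 as dimethyl acetal | CN(C)CC1[C@@H]2CC[C@@H]3[C@](C2)(C(=O)OC[C@]34C(=O)C=CC(C)(C)[C@H]4C(OC)OC)[C@@H]1OC(C)=O | intermediate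
16 | amine N-oxide of 15 | C[N+](C)([O-])CC1[C@@H]2CC[C@@H]3[C@](C2)(C(=O)OC[C@]34C(=O)C=CC(C)(C)[C@H]4C(OC)OC)[C@@H]1OC(C)=O | intermediate
17 | 6-dimethyl acetal of the target (5R,8S,9S,10S,13R,15R) | C=C1[C@@H]2CC[C@@H]3[C@](C2)(C(=O)OC[C@]34C(=O)C=CC(C)(C)[C@H]4C(OC)OC)[C@@H]1OC(C)=O | intermediate
18 | CNP0108627.4 (5R,8S,9S,10S,13R,15R) | C=C1[C@@H]2CC[C@@H]3[C@](C2)(C(=O)OC[C@]32C(=O)C=CC(C)(C)[C@H]2C=O)[C@@H]1OC(C)=O | target

**Step count**
Total: 11 steps. Longest linear sequence: 11 steps (1 to 18; 7 is bought).

**Steps most likely to fail**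

Step 6. The neopentylic carbinol may ionise slowly, the enolate may attack the open allyl terminus or react at oxygen, and facial control at C8 may be weak. Fallback: from 8, SOCl2 in Et2O at 0 °C should give, with allylic transposition, the primary (E)-allylic chloride F1. Cs2CO3 in MeCN should then close the same lactone by a metal-free intramolecular SN2′ alkylation at C9 (direct SN2 at C12 would need a trans-cyclooctene lactone), which comes back to 9.

Step 8. The hydroboration may touch one of the enones, the oxygen-started radical chain may stall, or the boron enolate may be protonated before it is aminomethylated. Fallback: set out from 9, before the dehydrogenation. Hydroboration–oxidation (9-BBN; NaBO3·4H2O) should give the primary alcohol F2, Appel iodination (I2, PPh3, imidazole) the iodide F3, and IBX the iodo enone F4. A tin hydride radical cyclisation (Bu3SnH, AIBN, slow addition, benzene, 80 °C) should then give the tetracyclic 15-ketone F5, and LiN(SiMe3)2 followed by Eschenmoser's salt should come back to 13.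

Step 9. Hydride may also reduce the ring A enone, or the β-amino ketone may lose the amine before it is reduced. Fallback: from 13, reduce both carbonyl groups on purpose (NaBH4, CeCl3·7H2O, MeOH, −20 °C) to the diol F6 and re-oxidise only the allylic C1 alcohol with MnO2 (CH2Cl2, rt), which comes back to 14; acetylation then follows as in step 9.

**Further compounds**
F1 | step 6 | [(1S,6R)-1-[(E)-3-chloroprop-1-en-1-yl]-6-(dimethoxymethyl)-5,5-dimethyl-2-oxocyclohex-3-en-1-yl]methyl 2-oxocyclopentane-1-carboxylate | O=C1CCCC1C(=O)OC[C@@]1(/C=C/CCl)C(=O)C=CC(C)(C)[C@H]1C(OC)OC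
F2 | step 8 | primary alcohol from 9 (2-hydroxyethyl on C9 in place of ethenyl) | OCC[C@@H]1[C@]2(CCCC2=O)C(=O)OC[C@]13C(=O)C=CC(C)(C)[C@H]3C(OC)OC
F3 | step 8 | primary iodide from F2 (2-iodoethyl on C9) | ICC[C@@H]1[C@]2(CCCC2=O)C(=O)OC[C@]13C(=O)C=CC(C)(C)[C@H]3C(OC)OC
F4 | step 8 | iodo enone (F3 with a 2-oxocyclopent-3-ene ring D) | ICC[C@@H]1[C@]2(CC=CC2=O)C(=O)OC[C@]13C(=O)C=CC(C)(C)[C@H]3C(OC)OC
F5 | step 8 | (5R,8S,9S,10S,13R)-tetracyclic 15-ketone without substituent on C16, C6 as dimethyl acetal | O=C1C[C@@H]2CC[C@@H]3[C@]1(C2)C(=O)OC[C@]34C(=O)C=CC(C)(C)[C@H]4C(OC)OC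
F6 | step 9 | 1,15-diol from 13 (C1 allylic alcohol as epimers, 15R) | CN(C)CC1[C@@H]2CC[C@@H]3[C@](C2)(C(=O)OC[C@]34C(O)C=CC(C)(C)[C@H]4C(OC)OC)[C@@H]1O
A1 | direct plan | (1S,2R,5R,7R)-7-acetoxy-2-hydroxy-6-[(phenylsulfanyl)methyl]bicyclo[3.2.1]octane-1-carboxylic acid | c1ccccc1SCC1[C@@H]2CC[C@@H](O)[C@](C2)(C(=O)O)[C@@H]1OC(C)=O
A2 | direct plan | 2-(chloromethyl)-6,6-dimethyl-3-oxocyclohexa-1,4-diene-1-carbaldehyde | O=CC1=C(CCl)C(=O)C=CC1(C)C
A3 | direct plan | (2-formyl-3,3-dimethyl-6-oxocyclohexa-1,4-dien-1-yl)methyl ester of A1 | c1ccccc1SCC1[C@@H]2CC[C@@H](O)[C@](C2)(C(=O)OCC2=C(C=O)C(C)(C)C=CC2=O)[C@@H]1OC(C)=O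
A4 | direct plan | 17-(phenylsulfanyl)-16,17-dihydro derivative of the target | c1ccccc1SCC1[C@@H]2CC[C@@H]3[C@](C2)(C(=O)OC[C@]32C(=O)C=CC(C)(C)[C@H]2C=O)[C@@H]1OC(C)=O
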